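Readings and results come from a simulation for substances that don't exist, noise included.

Leave the charge alone.

all flasks: impurity 0.38 mM

| run | free monomer | transfer agent | pre-initiator | remark | time |
|---|---|---|---|---|---|
| alder | 0.010 M | 0.30 mM | 1.1 mM | run made earlier |  |
| maple | 0.010 M | 0.30 mM | 1.8 mM | run made earlier |  |
| elm | 0.0050 M | 0.30 mM | 0.81 mM | run made earlier |  |
| eta | 0.010 M | 0.300 mM | 0.81 mM |  | 5.0 min |
| gamma | 0.010 M | 0.300 mM | 0.81 mM |  | 1.5 min |

| run | time / min | monomer in chains / % | free monomer / % |
|---|---|---|---|
| alder | 0.417 | 2.5 | 97.7 |
| alder | 1.33 | 21.0 | 79.1 |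
| alder | 2.50 | 80.8 | 19.4 |
| alder | 4.00 | 98.6 | 1.1 |
| alder | 5.00 | 99.7 | 0.3 |
| maple | 0.417 | 4.0 | 95.5 |
| maple | 0.833 | 20.8 | 79.1 |
| maple | 1.33 | 68.3 | 32.2 |
| maple | 2.50 | 99.5 | 1.1 |
| maple | 5.00 | 99.5 | 0.3 |
| elm | 0.417 | 0.2 | 99.8 |
| elm | 1.33 | 5.9 | 92.5 |
| elm | 2.50 | 34.6 | 64.2 |
| elm | 4.00 | 83.0 | 17.9 |
| elm | 5.00 | 93.9 | 7.7 |

(each reading ± 0.5 percentage points)

- the average divides the monomer in chains by the number of chains begun, living and dead together
- the earlier runs were read with a standard deviation of 0.5 percentage points
- the earlier runs do not show the number of chains; that part of a forecast is a guess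

- which of the two ends with the longer chains by the average number of monomer units in a chain (chains begun, living or dead) ("neither" if they lie within 10%) (eta / gamma / neither)
- average number of monomer units in a chain (chains begun, living or dead) at the end, eta
- average number of monomer units in a chain (chains begun, living or dead) at the end, gamma

Bench note: eta and gamma are one charge, read at 5.0 min and at 1.5 min.

1. In the flask: free monomer, [M] = 0.010 M; transfer agent, [T] = 0.300 mM; impurity; pre-initiator. Elm, with the same pre-initiator, starts slowly, with 0.2% in chains at 0.417 min.

2. To come, taking loss of free monomer as first order in it: eta should lie near elm's 93.9% at 5.00 min, and gamma low on the curve, near elm's 5.9% at 1.33 min.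

3. The earlier runs do not show the chains, so this reckoning assumes that each closing chain uses one transfer agent. Growth rate divided by closing rate then loses both time and the unknown count of living ends: the running length (kinetic chain length) goes as [M]/[T].

4. Carried to the limit where both have fully reacted and every chain is closed, the average length becomes 33.3, the charge ratio, free monomer charged per transfer agent charged.

5. Do not add free monomer or transfer agent: the charge ratio is reckoned on these charges.

6. If [M]/[T] falls during a run, the average falls towards the charge ratio from above. That fall is a guess, but it is the one committed to here: eta near 33.3, gamma above it, gamma longer.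

The forecast gave 15 for eta and 4 for gamma: “Eta ends longer”.

    living end + transfer agent → dead chain (kL = 140 M⁻¹ s⁻¹)
    free monomer + initiator → living end + monomer in chains (k = 17.0 M⁻¹ s⁻¹)
    pre-initiator → initiator (k = 0.00630 s⁻¹)
    free monomer + living end → monomer in chains + living end, rate k4*[living end]*[free monomer] (k = 320 M⁻¹ s⁻¹)
    initiator + impurity → spent initiator (k = 10000 M⁻¹ s⁻¹)

The simulation gives 36.8 for eta and 49.4 for gamma, so gamma ends longer. In gamma at 1.50 min, with impurity at 16.3% of its charge, initiator meeting impurity had given 3.18 × 10⁻⁴ M of spent initiator, while monomer in chains stood at 14.2% and dead chain at 1.91 × 10⁻⁵ M. In eta at 5.00 min, with impurity at 0%, monomer in chains stood at 94.3%, and living ends closing on transfer agent had given 2.11 × 10⁻⁴ M of dead chain, with 29.7% of transfer agent left. Eta's flask left until 12 min keeps 5.0% of its transfer agent and stands at 32.8, level with the charge ratio of 33.3.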